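## The problem

The target joins three rings. Ring A, a 2-acylcyclohexane-1,3,5-trione drawn as its enol, is spiro-linked to ring B, a cyclohexane, which is cis-fused to ring C, a cyclopentane. The spiro carbon is stereogenic only because the two ring-A carbonyls flanking it differ. The carbonyl leading to the methyl/prenyl quaternary carbon must lie on the face of ring B that carries the ring-B hydroxyl and ring C.

Rings B and C hold four contiguous stereocentres: two ring-fusion CH groups and two tertiary methyl carbinols. Once the cis fusion is fixed in absolute terms it can steer both carbinols through convex-face additions. The ring-B carbinol methyl group, axial in the favoured chair, can then steer the spiro centre.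

The methyl/prenyl quaternary carbon of ring A lies across a flat carbonyl from the spiro centre and faces two nearly equivalent half-spaces. Nothing in the molecule can control it, so it has to be brought in already resolved. The (R)-2-methylbutanoyl stereocentre is alpha to a carbonyl and should enter last.

Several groups are sensitive. The enolised beta-triketone is open to retro-Claisen cleavage and to O- versus C-reactivity. The prenyl alkene rules out ozone, hydrogenation and strong acid once it is present, and acid would also cyclise the enol onto it. The two tertiary alcohols dehydrate in acid and sit 1,3-cis to a ring-A carbonyl.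

The feature that invites the key step is that the C(Me)(OH) carbon of ring C is bonded directly to a ring-fusion carbon of ring B and to a ring CH2. That array results when the fusion carbon of a cis-fused 1-acetylcyclobutanol shifts from the carbinol carbon to the acetyl carbon. The old carbinol carbon becomes a ketone at the ring-C position where the target has CH2.

## Retrosynthesis

**Side chain.** Target 33 is the bis-desilylated form of 32. In 32 the bond between the ring-A enol carbon and the side-chain carbonyl is cut, giving trione 29 and (R)-2-methylbutanoic acid 30. Carrying the acyl group through the ring-A closure instead would expose its alpha stereocentre to strong base. The forward step has to acylate at carbon without enolising the acid.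

**Ring A.** Trione 29 is cut at the C(=O)–CH2 bond (Dieckmann) to give 28. Compound 28 is cut at the spiro carbon–C(=O) bond into ester 19 and acid chloride 27. The neighbouring cut, alkylating a preformed spiro trione with prenyl bromide or methyl iodide, would have to choose between two near-identical faces of a flat ring. Bringing the quaternary carbon in as enantiopure 27 removes that problem. The forward acylation must join two fully substituted carbons through a ketone and must occur on the enolate face opposite the axial ring-B methyl group.

**Fragment 27.** The acid chloride comes from tert-butyl ester 25. The C–prenyl bond of 25 is cut to give valine-derived enamine 22 and prenyl bromide 23. Enamine 22 comes from tert-butyl 2-methylacetoacetate 20 and L-valine tert-butyl ester 21. An auxiliary is preferred to a late resolution because the centre, once quaternary, cannot be corrected.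

**Ring-C carbonyl.** Ester 19 is the deoxygenated form of alpha-ketol 15. The ketone is removed by silylation (16), reduction (17), thiocarbonylation (18) and radical reduction. These steps form no skeletal bond; they are the cost of the key step.

**Key disconnection.** In 15 the bond between the ring-fusion carbon and the ring-C carbinol carbon is cut and the fusion carbon is reconnected to the adjacent carbonyl carbon. This is the reverse of an alpha-ketol shift and gives the cis-bicyclo[4.2.0] 1-acetylcyclobutanol 14. A cyclopentane carrying a tertiary carbinol with defined configuration is thereby reduced to a cyclobutanone adduct. The forward step has to move the fusion CH rather than the ring CH2 and relay the cyclobutanol configuration to the new carbinol.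

**Acetyl group.** Compound 14 is cut at the cyclobutane–acetyl bond to cyclobutanone 12 and an acetyl anion equivalent (via enol ether 13). The alternative of photoadding an olefin that already carries oxygen and masked acetyl would leave the carbinol configuration to an uncontrolled exo/endo ratio. Addition to the ketone from the convex face puts the hydroxyl endo, where the chelated shift needs it.

**Ring-B carbinol.** Cyclobutanone 12 comes from alcohol 11, acetate 10 and carbinol 9. In 9 the C–CH3 bond is cut to ketone 8. Ketone 8 is the mono-ester of photoadduct 7. One ester is removed before the methyl addition because an axial ester would sit syn to the trajectory that gives the required carbinol. The centre so created is erased again at the enolate stage of 19.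

**Cyclobutane.** Photoadduct 7 is cut at both four-ring bonds into enone 5 and vinyl acetate 6. This is a head-to-tail enone–olefin [2+2] photocycloaddition made enantioselective by a chiral Lewis acid. A silyl enol ether or ketene acetal would undergo Mukaiyama–Michael addition to the Lewis-acid-activated enone in the dark, so the oxygen is carried as an enol ester. The achiral, symmetrical enone keeps the enantio-determining step clean.

**Enone.** Enone 5 is cut at its C=C bond (aldol condensation) to keto aldehyde 4, which comes by ozonolysis from 3. Compound 3 is the alkylation product of dimethyl allylmalonate 1 and chloroacetone 2.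

## Roads not taken

**Alternative 1:** The cut is the spiro carbon–CH2 bond of ring B. In the forward sense the enolised ring-A carbon, already carrying its side arm, adds to an exocyclic methylene carbon of a cyclopentanone in that arm. This closes ring B and gives the spiro tricyclic ring-C ketone A1. The addition is reversible, so the spiro and fusion centres could settle under equilibrium.
- Merits: ring A with its acyl chain, methyl and prenyl groups is assembled early by known acylphloroglucinol chemistry, and the route is convergent and short.
- Weak points: the equilibrium position is unknown, and the target places a ring-A carbonyl axial and syn to the ring-B methyl group, which is not obviously the favoured isomer. The ring-A quaternary centre must be set beforehand with no relay to the rest. The enol can add through oxygen to give a pyran. The last methyl addition must find the ring-C ketone of A1 beside a free triketone.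
- Comparison: this road is clearly better in step count and convergence. The chosen plan offers instead a kinetic, arguable control element for every centre and a defined step where absolute configuration enters.

**Alternative 2:** The cut takes both cyclobutane bonds at once. A ketene generated in the chain adds across a tethered vinyl group, closing ring B and the cyclobutanone in one thermal step to give the cis-bicyclo[4.2.0]octanone ketal gem-diester A2.
- Merits: no photochemistry, the regiochemistry is dictated by the tether, cis fusion is guaranteed, and A2 could enter the chosen sequence at the cyclobutanone stage. In regiochemical certainty it is as good as or better than the photocycloaddition.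
- Weak points: a monosubstituted, unactivated vinyl group is a poor partner for a ketene, and the developing positive charge would sit next to the ketal carbon. Asymmetric induction would have to come from a C2-symmetric ketal whose stereocentres are remote from the new ones. The ring-B ketone would still face the axial-ester problem at the methyl addition.
- Comparison: similar length. The chosen plan relies on a well-behaved enone photocycloaddition and a catalytic enantio-determining step.

**Alternative 3:** The cut is the bond between the ring-B carbonyl carbon and the adjacent fusion carbon. A chiral carbene turns an aldehyde into an acyl anion equivalent that adds to the beta carbon of a tethered cyclopentenone (Stetter reaction), giving the cis-hydrindane-1,4-dione gem-diester A3.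
- Merits: catalytic and asymmetric, and it reaches the hydrindane with ketones exactly where the target has its two carbinols. No cyclobutane detour or deoxygenation is needed, so it is several steps shorter.
- Weak points: the acceptor is an alpha-substituted cyclic enone, a demanding case for this reaction. A3 is a 1,4-diketone open to epimerisation and aldol chemistry. Both carbinols would then rest on Grignard additions, one of them on the ring-B ketone with an axial ester in the way.
- Comparison: better step economy. The chosen plan sets the ring-C carbinol by a stereospecific relay instead of a second face-selective addition, and performs its asymmetric step on a simple achiral enone.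

Key step: step 11

## Assumptions

- The antipode of the oxazaborolidine in step 4 and the additive system (or valine antipode) in step 17 are taken to be those that give the configurations drawn; which they are must be established on the first runs.
- The target is handled as the enol tautomer drawn; its other enol and hemiketal forms are the same compound.

## Route

Locants: bicyclo[4.2.0]octanes are numbered C1 (fusion, next to C2), C2 (ring-B ketone or carbinol), C4 (ester carbon), C6 (fusion), C7 (four-ring carbon on C6), C8 (four-ring CH2). Octahydroindenes are numbered C1 (ring-C carbinol), C2, C3, C3a, C4 (ring-B carbinol), C6 (ester carbon), C7a.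

Step 1
Reactants: 1 dimethyl 2-allylmalonate; 2 chloroacetone
Product: 3 dimethyl 2-allyl-2-(2-oxopropyl)malonate
Conditions: NaH, THF, 0 °C; then 2, NaI (cat.), 0 °C → rt
Reagents that add atoms: none
Why: Alkylation of the sodium malonate enolate by the alpha-chloroketone (SN2, helped by in situ iodide exchange); no stereocentre is formed.

Step 2
Reactants: 3 dimethyl 2-allyl-2-(2-oxopropyl)malonate
Product: 4 dimethyl 2-(2-oxoethyl)-2-(2-oxopropyl)malonate
Conditions: O3, CH2Cl2/MeOH, −78 °C; then Me2S, −78 °C → rt
Reagents that add atoms: ozone, O=[O+][O-]
Why: Ozonolysis with reductive work-up cleaves the only alkene to the aldehyde; ketone and esters are inert.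

Step 3
Reactants: 4 dimethyl 2-(2-oxoethyl)-2-(2-oxopropyl)malonate
Product: 5 dimethyl 5-oxocyclohex-3-ene-1,1-dicarboxylate
Conditions: piperidine (0.2 equiv), AcOH (0.2 equiv), toluene, 80 °C
Reagents that add atoms: none
Why: Intramolecular aldol condensation of a 1,5-keto aldehyde; only attack of the methyl-ketone carbon on the aldehyde closes a six-membered ring (every other pairing would give a four-membered ring), and the quaternary carbon stops the enone from migrating toward the esters.

Step 4
Reactants: 5 dimethyl 5-oxocyclohex-3-ene-1,1-dicarboxylate; 6 vinyl acetate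
Product: 7 dimethyl (1R,6R)-7-acetoxy-2-oxobicyclo[4.2.0]octane-4,4-dicarboxylate (cis-fused; both C7 epimers)
Conditions: 6 (10 equiv), AlBr3-activated (R)-3,3-bis(3,5-dimethylphenyl)-1-(2,4,6-trifluorophenyl)tetrahydro-1H,3H-pyrrolo[1,2-c][1,3,2]oxazaborole (50 mol%), hν (366 nm), CH2Cl2, −78 °C; then basic Al2O3, CH2Cl2, rt
Reagents that add atoms: none
Why: Enone–olefin [2+2] photocycloaddition under chromophore activation by a chiral Lewis acid, a known reaction of cyclohexenones applied here to an enol ester; the head-to-tail orientation usual for donor olefins bonds the acetoxy carbon to the enone beta carbon, the bound catalyst shields one enone face and fixes C6, and alumina epimerises any trans-fused adduct at C1 to the cis ring fusion.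

Step 5
Reactants: 7 dimethyl (1R,6R)-7-acetoxy-2-oxobicyclo[4.2.0]octane-4,4-dicarboxylate
Product: 8 methyl (1R,6R)-7-acetoxy-2-oxobicyclo[4.2.0]octane-4-carboxylate (cis-fused; epimers at C4 and C7)
Conditions: LiCl, H2O, DMSO, 150 °C
Reagents that add atoms: none
Why: Krapcho dealkoxycarbonylation (chloride SN2 at a methyl group, loss of CO2, protonation); one ester is removed here because an axial ester syn to the incoming nucleophile would otherwise contest the face selection of step 6, and the new C–H centre is erased in step 19.

Step 6
Reactants: 8 methyl (1R,6R)-7-acetoxy-2-oxobicyclo[4.2.0]octane-4-carboxylate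
Product: 9 methyl 7-acetoxy-2-hydroxy-2-methylbicyclo[4.2.0]octane-4-carboxylate (cis-fused; 2-OH cis to C8, 2-methyl cis to H-1; epimers at C4 and C7)
Conditions: MeMgBr, CeCl3, THF, −78 °C
Reagents that add atoms: methylmagnesium bromide, C[Mg]Br
Why: 1,2-Addition of a methylcerium/Grignard reagent to the ketone; with the second ester gone, each C4 epimer has a conformer in which the face anti to the four-membered ring is open, so methyl should enter cis to H-1 and leave the hydroxyl cis to the cyclobutane, while cerium suppresses enolisation and the low temperature spares acetate and ester.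

Step 7
Reactants: 9 methyl 7-acetoxy-2-hydroxy-2-methylbicyclo[4.2.0]octane-4-carboxylate
Product: 10 methyl 7-acetoxy-2-methyl-2-(triethylsilyloxy)bicyclo[4.2.0]octane-4-carboxylate
Conditions: TESOTf, 2,6-lutidine, CH2Cl2, −78 → 0 °C
Reagents that add atoms: triethylsilyl trifluoromethanesulfonate, CC[Si](CC)(CC)OS(=O)(=O)C(F)(F)F
Why: Silylation of a tertiary alcohol with a silyl triflate; the bulky ether on this face also disfavours lactonisation of the cis ester in later steps.

Step 8
Reactants: 10 methyl 7-acetoxy-2-methyl-2-(triethylsilyloxy)bicyclo[4.2.0]octane-4-carboxylate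
Product: 11 methyl 7-hydroxy-2-methyl-2-(triethylsilyloxy)bicyclo[4.2.0]octane-4-carboxylate (ester cis to the silyloxy group; C7 epimers)
Conditions: NaOMe (0.3 equiv), MeOH, 50 °C
Reagents that add atoms: none
Why: Zemplén-type transesterification frees the cyclobutanol, and the same methoxide equilibrates the ring ester to the equatorial epimer cis to the silyloxy group (the other would be syn-axial to the ring methyl), giving one diastereomer to handle.

Step 9
Reactants: 11 methyl 7-hydroxy-2-methyl-2-(triethylsilyloxy)bicyclo[4.2.0]octane-4-carboxylate
Product: 12 methyl 2-methyl-7-oxo-2-(triethylsilyloxy)bicyclo[4.2.0]octane-4-carboxylate (cis-fused)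
Conditions: Dess–Martin periodinane, NaHCO3, CH2Cl2, rt
Reagents that add atoms: none
Why: Dess–Martin oxidation of the secondary cyclobutanol converges both C7 epimers on one cyclobutanone; the buffer protects the silyl ether.

Step 10
Reactants: 12 methyl 2-methyl-7-oxo-2-(triethylsilyloxy)bicyclo[4.2.0]octane-4-carboxylate
Product: 14 methyl 7-acetyl-7-hydroxy-2-methyl-2-(triethylsilyloxy)bicyclo[4.2.0]octane-4-carboxylate (7-OH endo, cis to the six-membered ring; acetyl exo), via enol ether 13 (not isolated)
Conditions: ethyl vinyl ether, t-BuLi, THF, −78 → 0 °C (gives CH2=C(OEt)Li); then 12, −78 °C; then 0.5 M HCl, THF, 0 °C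
Reagents that add atoms: ethyl vinyl ether, C=COCC; water, O
Why: 1,2-Addition of an acetyl anion equivalent to the strained, very electrophilic cyclobutanone, faster than attack on the ester; the nucleophile enters from the convex face (that of the angular hydrogens) so the hydroxyl ends endo, and brief dilute acid hydrolyses the enol ether to the methyl ketone without cleaving the tertiary silyl ether.

Step 11
Reactants: 14 methyl 7-acetyl-7-hydroxy-2-methyl-2-(triethylsilyloxy)bicyclo[4.2.0]octane-4-carboxylate
Product: 15 methyl 1-hydroxy-1,4-dimethyl-2-oxo-4-(triethylsilyloxy)octahydro-1H-indene-6-carboxylate (cis-fused; 1-OH on the concave face toward ring B, 1-methyl cis to H-7a)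
Conditions: Al(OtBu)3 (0.3 equiv), toluene, 80 °C
Reagents that add atoms: none
Why: Alpha-ketol (acyloin) rearrangement, the same reaction type as the aluminium-alkoxide ring expansion of 1-acylcyclobutanols to 2-hydroxycyclopentanones and the D-homoannulation of 17-hydroxy-20-keto steroids. The tertiary hydroxyl exchanges onto aluminium, which also binds the acetyl oxygen, so the C–O and C=O bonds are held syn-periplanar in a five-membered chelate. From this chelate the ring-fusion carbon C6 shifts with retention from C7 to the acetyl carbon, while C7 becomes the ketone and the acetyl carbon the new alkoxide. Ring C is therefore formed by one-carbon enlargement of the four-membered ring through a 1,2-shift and not by an end-to-end cyclisation, so no exo/endo ring-closure descriptor applies; release of cyclobutane strain makes the shift irreversible. The one new stereocentre, the ring-C carbinol carbon, is controlled by the configuration of C7: in the chelate the migrating carbon can reach only the acetyl face on its own side, which puts the new hydroxyl on the concave face and the methyl group cis to the angular hydrogens, as in the target. The step needs migration of the fusion CH in preference to the ring CH2, which the higher migratory aptitude of the more substituted carbon should secure, and it needs the chelated and not the dipole-opposed geometry, which an aluminium alkoxide in a non-coordinating solvent secures. The sub-stoichiometric, non-nucleophilic tert-butoxide leaves the methyl ester and the tertiary silyl ether alone, and the moderate temperature guards against a second ketol shift of the product.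

Step 12
Reactants: 15 methyl 1-hydroxy-1,4-dimethyl-2-oxo-4-(triethylsilyloxy)octahydro-1H-indene-6-carboxylate
Product: 16 methyl 1,4-dimethyl-2-oxo-1,4-bis(triethylsilyloxy)octahydro-1H-indene-6-carboxylate
Conditions: TESOTf, 2,6-lutidine, CH2Cl2, −78 → 0 °C
Reagents that add atoms: triethylsilyl trifluoromethanesulfonate, CC[Si](CC)(CC)OS(=O)(=O)C(F)(F)F
Why: Silylation of the tertiary alpha-ketol hydroxyl; it prevents cyclic thiocarbonate formation in the deoxygenation and O-acylation in step 19.

Step 13
Reactants: 16 methyl 1,4-dimethyl-2-oxo-1,4-bis(triethylsilyloxy)octahydro-1H-indene-6-carboxylate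
Product: 17 methyl 2-hydroxy-1,4-dimethyl-1,4-bis(triethylsilyloxy)octahydro-1H-indene-6-carboxylate (either C2 epimer)
Conditions: NaBH4, MeOH, 0 °C
Reagents that add atoms: none
Why: Hydride reduction of the ketone; the ester is untouched and the configuration of the new carbinol is irrelevant because it is removed.

Step 14
Reactants: 17 methyl 2-hydroxy-1,4-dimethyl-1,4-bis(triethylsilyloxy)octahydro-1H-indene-6-carboxylate
Product: 18 methyl 2-[(1H-imidazol-1-ylcarbonothioyl)oxy]-1,4-dimethyl-1,4-bis(triethylsilyloxy)octahydro-1H-indene-6-carboxylate
Conditions: 1,1'-thiocarbonyldiimidazole, DMAP (cat.), ClCH2CH2Cl, 70 °C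
Reagents that add atoms: 1,1'-thiocarbonyldiimidazole, S=C(n1ccnc1)n1ccnc1
Why: Thiocarbonylation of the secondary alcohol under neutral conditions, which avoids the base-induced 1,2-silyl migration that xanthate formation with NaH could cause.

Step 15
Reactants: 18 methyl 2-[(1H-imidazol-1-ylcarbonothioyl)oxy]-1,4-dimethyl-1,4-bis(triethylsilyloxy)octahydro-1H-indene-6-carboxylate
Product: 19 methyl 1,4-dimethyl-1,4-bis(triethylsilyloxy)octahydro-1H-indene-6-carboxylate (cis-fused; ester cis to the 4-silyloxy group)
Conditions: Bu3SnH, AIBN (cat.), toluene, 100 °C
Reagents that add atoms: none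
Why: Barton–McCombie deoxygenation: the stannyl radical adds to C=S, the secondary radical is released and abstracts hydrogen; no alkene is present yet and a beta-silyloxy radical does not fragment.

Step 16
Reactants: 20 tert-butyl 2-methyl-3-oxobutanoate; 21 L-valine tert-butyl ester
Product: 22 tert-butyl (Z)-3-{[(S)-1-tert-butoxy-3-methyl-1-oxobutan-2-yl]amino}-2-methylbut-2-enoate
Conditions: TsOH (cat.), benzene, reflux (−H2O)
Reagents that add atoms: none
Why: Condensation of the beta-keto ester with the amino ester gives the hydrogen-bonded (Z)-enamino ester; water is removed azeotropically.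

Step 17
Reactants: 22 tert-butyl (Z)-3-{[(S)-1-tert-butoxy-3-methyl-1-oxobutan-2-yl]amino}-2-methylbut-2-enoate; 23 prenyl bromide
Product: 25 tert-butyl (S)-2-acetyl-2,5-dimethylhex-4-enoate, via alkylated ketimine 24 (not isolated)
Conditions: LDA, toluene, −78 °C; HMPA (2 equiv), 23, −78 → −20 °C; then 1 M HCl, 0 °C
Reagents that add atoms: water, O
Why: Auxiliary-controlled alkylation of a lithiated beta-enamino ester, known for acyclic alpha-alkyl beta-keto esters: lithium is chelated by the enamine nitrogen and the valine ester carbonyl, the isopropyl group shields one face, prenyl bromide reacts SN2 at the other to set the quaternary centre, and acid hydrolysis of the ketimine returns the ketone and the auxiliary.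

Step 18
Reactants: 25 tert-butyl (S)-2-acetyl-2,5-dimethylhex-4-enoate
Product: 27 (S)-2-acetyl-2,5-dimethylhex-4-enoyl chloride, via trimethylsilyl ester 26 (not isolated)
Conditions: TMSOTf (1.1 equiv), 2,6-lutidine, CH2Cl2, 0 °C; then (COCl)2, DMF (cat.), 0 °C → rt
Reagents that add atoms: trimethylsilyl trifluoromethanesulfonate (silicon only in 26), C[Si](C)(C)OS(=O)(=O)C(F)(F)F; oxalyl chloride, ClC(=O)C(Cl)=O
Why: The silyl triflate cleaves the tert-butyl ester aprotically (loss of isobutene) to the silyl ester, which oxalyl chloride/DMF converts directly into the acid chloride; this avoids the decarboxylation-prone free beta-keto acid and protic acid that would cyclise the acid onto the prenyl alkene, and the quaternary centre cannot epimerise.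

Step 19
Reactants: 19 methyl 1,4-dimethyl-1,4-bis(triethylsilyloxy)octahydro-1H-indene-6-carboxylate; 27 (S)-2-acetyl-2,5-dimethylhex-4-enoyl chloride
Product: 28 methyl 6-[(S)-2-acetyl-2,5-dimethylhex-4-enoyl]-1,4-dimethyl-1,4-bis(triethylsilyloxy)octahydro-1H-indene-6-carboxylate (new acyl group cis to the 4-silyloxy group and to ring C; ester trans)
Conditions: LDA, THF, −78 °C; then 27, −78 → −40 °C
Reagents that add atoms: none
Why: Claisen-type C-acylation of a lithium ester enolate by an acid chloride, known for joining two fully substituted carbons through a ketone (isobutyrate enolate with pivaloyl chloride); in the favoured chair the ring-B methyl is axial and blocks the axial face of the exocyclic enolate, so the acyl group should enter equatorially, cis to the ring-B silyloxy group, which is the spiro configuration of the target.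

Step 20
Reactants: 28 methyl 6-[(S)-2-acetyl-2,5-dimethylhex-4-enoyl]-1,4-dimethyl-1,4-bis(triethylsilyloxy)octahydro-1H-indene-6-carboxylate
Product: 29 3-methyl-3-prenyl-1',4'-dimethyl-1',4'-bis(triethylsilyloxy)octahydrospiro[cyclohexane-1,6'-indene]-2,4,6-trione (ring A without its acyl group; configuration as in the SMILES)
Conditions: LiHMDS (2.2 equiv), THF, −78 → 0 °C; aq. NH4Cl
Reagents that add atoms: none
Why: Dieckmann condensation: the only enolisable position, the acetyl methyl, closes a six-membered ring onto the methyl ester as in the classical syncarpic acid synthesis; the acidic trione is deprotonated by the second equivalent of base, which drives the closure, and a non-nucleophilic amide base avoids retro-Claisen cleavage of the non-enolisable 1,3-dicarbonyl units.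

Step 21
Reactants: 29 3-methyl-3-prenyl-1',4'-dimethyl-1',4'-bis(triethylsilyloxy)octahydrospiro[cyclohexane-1,6'-indene]-2,4,6-trione; 30 (R)-2-methylbutanoic acid
Product: 32 bis(triethylsilyl) ether of the target, via enol ester 31 (not isolated)
Conditions: 30 (1.2 equiv), DCC, DMAP (0.3 equiv), CH2Cl2, 0 °C → rt
Reagents that add atoms: none
Why: Carbodiimide-mediated O-acylation of the enolised trione followed by DMAP-catalysed 1,3-acyl shift from oxygen to carbon, the standard route to 2-acylcyclohexane-1,3-diones; the hydrogen-bonded C-acyl triketone is the thermodynamic product and the alpha stereocentre of the acid is not enolised.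

Step 22
Reactants: 32 bis(triethylsilyl) ether of the target
Product: 33 target CNP0236509.3
Conditions: HF·pyridine, pyridine, THF, 0 °C → rt
Reagents that add atoms: none
Why: Fluoride cleavage of both tertiary triethylsilyl ethers; buffering with pyridine avoids acid-triggered cyclisation of the enol onto the prenyl group and dehydration of the tertiary alcohols.

## Compound list

1 | dimethyl 2-allylmalonate | C=CCC(C(=O)OC)C(=O)OC | starting material
2 | chloroacetone | CC(=O)CCl | starting material
3 | dimethyl 2-allyl-2-(2-oxopropyl)malonate | C=CCC(CC(C)=O)(C(=O)OC)C(=O)OC | intermediate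
4 | dimethyl 2-(2-oxoethyl)-2-(2-oxopropyl)malonate | O=CCC(CC(C)=O)(C(=O)OC)C(=O)OC | intermediate
5 | dimethyl 5-oxocyclohex-3-ene-1,1-dicarboxylate | O=C1C=CCC(C(=O)OC)(C(=O)OC)C1 | intermediate
6 | vinyl acetate | C=COC(C)=O | starting material
7 | dimethyl (1R,6R)-7-acetoxy-2-oxobicyclo[4.2.0]octane-4,4-dicarboxylate, cis-fused, C7 epimers | COC(=O)C1(C(=O)OC)C[C@@H]2[C@@H](CC2OC(C)=O)C(=O)C1 | intermediate
8 | methyl (1R,6R)-7-acetoxy-2-oxobicyclo[4.2.0]octane-4-carboxylate, cis-fused, C4 and C7 epimers | COC(=O)C1C[C@@H]2[C@@H](CC2OC(C)=O)C(=O)C1 | intermediate
9 | methyl 7-acetoxy-2-hydroxy-2-methylbicyclo[4.2.0]octane-4-carboxylate, 2-OH cis to the four-membered ring | COC(=O)C1C[C@@H]2[C@@H](CC2OC(C)=O)[C@@](C)(O)C1 | intermediate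
10 | methyl 7-acetoxy-2-methyl-2-(triethylsilyloxy)bicyclo[4.2.0]octane-4-carboxylate | COC(=O)C1C[C@@H]2[C@@H](CC2OC(C)=O)[C@@](C)(O[Si](CC)(CC)CC)C1 | intermediate
11 | methyl 7-hydroxy-2-methyl-2-(triethylsilyloxy)bicyclo[4.2.0]octane-4-carboxylate, ester cis to silyloxy, C7 epimers | COC(=O)[C@H]1C[C@@H]2[C@@H](CC2O)[C@@](C)(O[Si](CC)(CC)CC)C1 | intermediate
12 | methyl 2-methyl-7-oxo-2-(triethylsilyloxy)bicyclo[4.2.0]octane-4-carboxylate | COC(=O)[C@H]1C[C@@H]2[C@@H](CC2=O)[C@@](C)(O[Si](CC)(CC)CC)C1 | intermediate
13 | methyl 7-(1-ethoxyvinyl)-7-hydroxy-2-methyl-2-(triethylsilyloxy)bicyclo[4.2.0]octane-4-carboxylate, 7-OH endo | COC(=O)[C@H]1C[C@@H]2[C@@H](C[C@@]2(O)C(=C)OCC)[C@@](C)(O[Si](CC)(CC)CC)C1 | intermediate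
14 | methyl 7-acetyl-7-hydroxy-2-methyl-2-(triethylsilyloxy)bicyclo[4.2.0]octane-4-carboxylate, 7-OH endo | COC(=O)[C@H]1C[C@@H]2[C@@H](C[C@@]2(O)C(C)=O)[C@@](C)(O[Si](CC)(CC)CC)C1 | intermediate
15 | methyl 1-hydroxy-1,4-dimethyl-2-oxo-4-(triethylsilyloxy)octahydro-1H-indene-6-carboxylate, cis-fused | COC(=O)[C@H]1C[C@@H]2[C@@H](CC(=O)[C@]2(C)O)[C@@](C)(O[Si](CC)(CC)CC)C1 | intermediate
16 | methyl 1,4-dimethyl-2-oxo-1,4-bis(triethylsilyloxy)octahydro-1H-indene-6-carboxylate | COC(=O)[C@H]1C[C@@H]2[C@@H](CC(=O)[C@]2(C)O[Si](CC)(CC)CC)[C@@](C)(O[Si](CC)(CC)CC)C1 | intermediate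
17 | methyl 2-hydroxy-1,4-dimethyl-1,4-bis(triethylsilyloxy)octahydro-1H-indene-6-carboxylate, C2 epimers | COC(=O)[C@H]1C[C@@H]2[C@@H](CC(O)[C@]2(C)O[Si](CC)(CC)CC)[C@@](C)(O[Si](CC)(CC)CC)C1 | intermediate
18 | methyl 2-[(1H-imidazol-1-ylcarbonothioyl)oxy]-1,4-dimethyl-1,4-bis(triethylsilyloxy)octahydro-1H-indene-6-carboxylate | COC(=O)[C@H]1C[C@@H]2[C@@H](CC(OC(=S)n3ccnc3)[C@]2(C)O[Si](CC)(CC)CC)[C@@](C)(O[Si](CC)(CC)CC)C1 | intermediate
19 | methyl 1,4-dimethyl-1,4-bis(triethylsilyloxy)octahydro-1H-indene-6-carboxylate, cis-fused | COC(=O)[C@H]1C[C@@H]2[C@@H](CC[C@]2(C)O[Si](CC)(CC)CC)[C@@](C)(O[Si](CC)(CC)CC)C1 | intermediate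
20 | tert-butyl 2-methyl-3-oxobutanoate | CC(=O)C(C)C(=O)OC(C)(C)C | starting material
21 | L-valine tert-butyl ester | CC(C)[C@H](N)C(=O)OC(C)(C)C | starting material
22 | tert-butyl (Z)-3-{[(S)-1-tert-butoxy-3-methyl-1-oxobutan-2-yl]amino}-2-methylbut-2-enoate | C/C(N[C@@H](C(C)C)C(=O)OC(C)(C)C)=C(\C)C(=O)OC(C)(C)C | intermediate
23 | prenyl bromide (1-bromo-3-methylbut-2-ene) | CC(C)=CCBr | starting material
24 | tert-butyl (S)-2-{1-[(S)-1-tert-butoxy-3-methyl-1-oxobutan-2-yl]iminoethyl}-2,5-dimethylhex-4-enoate | CC(=N[C@@H](C(C)C)C(=O)OC(C)(C)C)[C@](C)(CC=C(C)C)C(=O)OC(C)(C)C | intermediate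
25 | tert-butyl (S)-2-acetyl-2,5-dimethylhex-4-enoate | CC(=O)[C@](C)(CC=C(C)C)C(=O)OC(C)(C)C | intermediate
26 | trimethylsilyl (S)-2-acetyl-2,5-dimethylhex-4-enoate | CC(=O)[C@](C)(CC=C(C)C)C(=O)O[Si](C)(C)C | intermediate
27 | (S)-2-acetyl-2,5-dimethylhex-4-enoyl chloride | CC(=O)[C@](C)(CC=C(C)C)C(Cl)=O | intermediate
28 | methyl 6-[(S)-2-acetyl-2,5-dimethylhex-4-enoyl]-1,4-dimethyl-1,4-bis(triethylsilyloxy)octahydro-1H-indene-6-carboxylate | CC(=O)[C@](C)(CC=C(C)C)C(=O)[C@]1(C[C@@H]2[C@@H](CC[C@]2(C)O[Si](CC)(CC)CC)[C@@](C)(O[Si](CC)(CC)CC)C1)C(=O)OC | intermediate
29 | 3-methyl-3-prenyl-1',4'-dimethyl-1',4'-bis(triethylsilyloxy)octahydrospiro[cyclohexane-1,6'-indene]-2,4,6-trione | C1C(=O)[C@](C)(CC=C(C)C)C(=O)[C@]2(C[C@@H]3[C@@H](CC[C@]3(C)O[Si](CC)(CC)CC)[C@@](C)(O[Si](CC)(CC)CC)C2)C1=O | intermediate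
30 | (R)-2-methylbutanoic acid | CC[C@@H](C)C(=O)O | starting material
31 | enol (R)-2-methylbutanoate of 29 (O-acyl isomer, one of two possible enol oxygens shown) | C1=C(OC(=O)[C@H](C)CC)[C@](C)(CC=C(C)C)C(=O)[C@]2(C[C@@H]3[C@@H](CC[C@]3(C)O[Si](CC)(CC)CC)[C@@](C)(O[Si](CC)(CC)CC)C2)C1=O | intermediate
32 | bis(triethylsilyl) ether of the target | CC[C@@H](C)C(=O)C1=C(O)[C@](C)(CC=C(C)C)C(=O)[C@]2(C[C@@H]3[C@@H](CC[C@]3(C)O[Si](CC)(CC)CC)[C@@](C)(O[Si](CC)(CC)CC)C2)C1=O | intermediate
33 | CNP0236509.3: 4-hydroxy-1',4'-dihydroxy-3,1',4'-trimethyl-5-[(R)-2-methylbutanoyl]-3-prenyl-octahydrospiro[cyclohex-4-ene-1,6'-indene]-2,6-dione | CC[C@@H](C)C(=O)C1=C(O)[C@](C)(CC=C(C)C)C(=O)[C@]2(C[C@@H]3[C@@H](CC[C@]3(C)O)[C@@](C)(O)C2)C1=O | target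

## Step count and least certain steps

Total: 22 steps. Longest linear sequence: 19 steps (steps 1–15 and 19–22); the fragment branch is steps 16–18.

**Step 11 (key step).** The shift may go astray by competing migration of the ring CH2, or by loss of chelation so that the dipole-opposed geometry delivers the epimeric carbinol. Both are possible because the two ring bonds are equally well aligned in the chelate and the substrate carries other Lewis-basic sites. Fallback: starting from cyclobutanone 12, one-carbon ring enlargement with TMSCHN2/BF3·OEt2 (migration of the less substituted CH2, desilylating work-up) gives methyl 4-methyl-1-oxo-4-(triethylsilyloxy)octahydro-1H-indene-6-carboxylate F1. MeMgBr/CeCl3 adds from the convex face to give the tertiary alcohol methyl 1-hydroxy-1,4-dimethyl-4-(triethylsilyloxy)octahydro-1H-indene-6-carboxylate F2. Silylation with TESOTf returns to the route at 19.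

**Step 4.** Binding of the Lewis acid by the ester groups of 5 or by the excess vinyl acetate may leave an unselective background cycloaddition, and head-to-head regioisomers may form. The catalysis has been proven with hydrocarbon olefins, not with enol esters. Fallback: starting from 5, direct irradiation (350 nm) with 6 and no Lewis acid gives the racemic adduct. After separation of the C7 epimers on silica it is resolved by preparative chromatography on a chiral stationary phase. The mirror-image adduct dimethyl (1S,6S)-7-acetoxy-2-oxobicyclo[4.2.0]octane-4,4-dicarboxylate F3 is discarded, and the route is rejoined at 7.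

**Step 19.** C–C bond formation between two fully substituted carbons may be outrun by proton transfer from the acetyl group of 27 or by O-acylation. Attack on the wrong enolate face through the minor chair would give the spiro epimer. Fallback: starting from 19, saponification (LiOH, THF/H2O) gives the acid 1,4-dimethyl-1,4-bis(triethylsilyloxy)octahydro-1H-indene-6-carboxylic acid F6. Carbonyldiimidazole converts it to the acyl imidazole F7. The lithium enolate of 25 (LDA, at the acetyl methyl) is acylated by F7 to the beta-diketone tert-butyl (S)-2-methyl-2-prenyl-3,5-dioxo-5-[1,4-dimethyl-1,4-bis(triethylsilyloxy)octahydro-1H-inden-6-yl]pentanoate F8. Its dianion (KHMDS, 2.2 equiv) closes from the ring carbon onto the tert-butyl ester, so the hindered bond forms intramolecularly, and the route is rejoined at 29.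

**Step 6.** Poor facial selectivity in the methyl addition is the likely failure, because the preferred face depends on a conformational balance of the flexible six-membered ring. Fallback: starting from 8, Wittig methylenation (Ph3P=CH2, THF) gives methyl 7-acetoxy-2-methylenebicyclo[4.2.0]octane-4-carboxylate F4. Mukaiyama hydration (Co(acac)2, PhSiH3, O2, i-PrOH) delivers oxygen, not carbon, to the accessible face, and the route is rejoined at 9. If methyl and oxygen both prefer the same face, one of the two sequences gives the required carbinol.

**Step 17.** Low facial discrimination in the alkylation of an acyclic aza-enolate, or some SN2' attack on prenyl bromide, would erode the enantiomeric purity of the quaternary centre. Fallback: starting from 20, asymmetric allylic alkylation with methyl prenyl carbonate, Pd2(dba)3 (a zerovalent palladium source) and (R,R)- or (S,S)-N,N'-(cyclohexane-1,2-diyl)bis[2-(diphenylphosphino)benzamide] goes directly to 25, with attack at the unsubstituted allyl terminus. This fallback makes no compound outside the list (entry F0).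

**Step 10.** Enolisation of the cyclobutanone or attack on the ester by the basic vinyl lithium may compete, and the acid hydrolysis may loosen the silyl ether. Fallback: starting from 12, addition of HC≡CMgBr (THF, −78 °C, convex face) gives methyl 7-ethynyl-7-hydroxy-2-methyl-2-(triethylsilyloxy)bicyclo[4.2.0]octane-4-carboxylate F5. Markovnikov hydration (Hg(OTf)2 cat., H2O, MeCN) returns to the route at 14.

## Further compounds

F0 | step 17 | none | none
F1 | step 11 | methyl 4-methyl-1-oxo-4-(triethylsilyloxy)octahydro-1H-indene-6-carboxylate | COC(=O)[C@H]1C[C@@H]2[C@@H](CCC2=O)[C@@](C)(O[Si](CC)(CC)CC)C1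
F2 | step 11 | methyl 1-hydroxy-1,4-dimethyl-4-(triethylsilyloxy)octahydro-1H-indene-6-carboxylate | COC(=O)[C@H]1C[C@@H]2[C@@H](CC[C@]2(C)O)[C@@](C)(O[Si](CC)(CC)CC)C1
F3 | step 4 | dimethyl (1S,6S)-7-acetoxy-2-oxobicyclo[4.2.0]octane-4,4-dicarboxylate | COC(=O)C1(C(=O)OC)C[C@H]2[C@H](CC2OC(C)=O)C(=O)C1
F4 | step 6 | methyl 7-acetoxy-2-methylenebicyclo[4.2.0]octane-4-carboxylate | COC(=O)C1C[C@@H]2[C@@H](CC2OC(C)=O)C(=C)C1
F5 | step 10 | methyl 7-ethynyl-7-hydroxy-2-methyl-2-(triethylsilyloxy)bicyclo[4.2.0]octane-4-carboxylate | COC(=O)[C@H]1C[C@@H]2[C@@H](C[C@@]2(O)C#C)[C@@](C)(O[Si](CC)(CC)CC)C1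
F6 | step 19 | 1,4-dimethyl-1,4-bis(triethylsilyloxy)octahydro-1H-indene-6-carboxylic acid | OC(=O)[C@H]1C[C@@H]2[C@@H](CC[C@]2(C)O[Si](CC)(CC)CC)[C@@](C)(O[Si](CC)(CC)CC)C1
F7 | step 19 | 1-{[1,4-dimethyl-1,4-bis(triethylsilyloxy)octahydro-1H-inden-6-yl]carbonyl}-1H-imidazole | O=C(n1ccnc1)[C@H]1C[C@@H]2[C@@H](CC[C@]2(C)O[Si](CC)(CC)CC)[C@@](C)(O[Si](CC)(CC)CC)C1
F8 | step 19 | tert-butyl (S)-2-methyl-2-prenyl-3,5-dioxo-5-[1,4-dimethyl-1,4-bis(triethylsilyloxy)octahydro-1H-inden-6-yl]pentanoate | CC(C)(C)OC(=O)[C@@](C)(CC=C(C)C)C(=O)CC(=O)[C@H]1C[C@@H]2[C@@H](CC[C@]2(C)O[Si](CC)(CC)CC)[C@@](C)(O[Si](CC)(CC)CC)C1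
A1 | alternative 1 | spiro tricyclic ring-C ketone | CC[C@@H](C)C(=O)C1=C(O)[C@](C)(CC=C(C)C)C(=O)[C@]2(C[C@@H]3[C@@H](CCC3=O)[C@@](C)(O)C2)C1=O
A2 | alternative 2 | cis-bicyclo[4.2.0]octanone ketal gem-diester | COC(=O)C1(C(=O)OC)C[C@@H]2[C@@H](CC2=O)C3(O[C@H](C)[C@@H](C)O3)C1
A3 | alternative 3 | cis-hydrindane-1,4-dione gem-diester | COC(=O)C1(C(=O)OC)C[C@@H]2[C@@H](CCC2=O)C(=O)C1
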